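The route cuts two bonds at the acetoxy bridgehead C8: C7–C8 and C8–O. C8, shared by rings A and B, and its benzylic ring B neighbour C7 both carry oxygen, so the pair is a hidden glycidic lactone spiro-fused to ring A. A Darzens condensation between the enolate of a ring A α-bromo lactone and O-silylated vanillin makes both bonds at once. It also closes the oxirane, sets C7 and C8, and turns the aldehyde oxygen into the future acetate oxygen. The precursor is an enantiopure trans-5-aryl-4-(alkoxymethyl)-3-bromobutyrolactone. Its C9' oxygen carries a ketal more acid-labile than the epoxide, so one later acid treatment closes ring B.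

Key step: step 8

Numbering and abbreviations: lignan numbering is used.
- C8 is the bridgehead that ends up acetoxylated, flanked by benzylic C7 and by C9 (OCH2).
- C8' is the CH bridgehead, flanked by benzylic C7' and by C9' (OCH2).
- Ring A holds C7', O, C9, C8, C8'. Ring B holds C7, O, C9', C8', C8.
- Ar = 3-methoxy-4-(triisopropylsilyloxy)phenyl, TIPS = triisopropylsilyl, MOP = 2-methoxypropan-2-yl.

Assumption: compounds 1, 3 and 4 are commercial, and aldol adduct 7 needs no more than a trace of mild acid to finish its lactonisation.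

Step 1
Reactants: 1 vanillin
Product: 2 3-methoxy-4-(triisopropylsilyloxy)benzaldehyde (O-TIPS vanillin)
Conditions: i-Pr3SiCl, imidazole, DMF, rt
Reagents that add atoms: chlorotriisopropylsilane, CC(C)[Si](Cl)(C(C)C)C(C)C
Why: Imidazole-promoted O-silylation of a phenol is routine, and the bulky TIPS group is chosen because an aryl silyl ether has to outlast hydroperoxide, tert-butoxide and borohydride later on yet still leave with buffered fluoride at the end.

Step 2
Reactants: 3 (S)-4-benzyl-1,3-oxazolidin-2-one; 4 methyl 4-chloro-4-oxobutanoate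
Product: 5 methyl 4-[(4S)-4-benzyl-2-oxo-1,3-oxazolidin-3-yl]-4-oxobutanoate
Conditions: Et3N, DMAP (10 mol%), CH2Cl2, 0 °C → rt
Reagents that add atoms: none
Why: DMAP-catalysed N-acylation of an oxazolidinone by an acid chloride needs no strong base and leaves the methyl ester and the auxiliary stereocentre untouched.

Step 3
Reactants: 5 succinate imide; 2 O-TIPS vanillin
Product: 8 trans lactone imide (7'S,8'S), via Z boron enolate 6 (not isolated), via syn aldol adduct 7 (not isolated)
Conditions: n-Bu2BOTf, i-Pr2NEt, CH2Cl2, 0 °C; 2, −78 → 0 °C; H2O2, pH 7 buffer, MeOH, 0 °C; then PPTS (5 mol%), CH2Cl2, rt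
Reagents that add atoms: dibutylboron triflate, CCCCB(CCCC)OS(=O)(=O)C(F)(F)F (its atoms stay only in 6)
Why: Evans syn aldol reaction: soft enolisation touches only the imide side of the succinate, the Z boron enolate 6 meets 2 in a Zimmerman–Traxler chair on the face left open by the (S)-benzyl group, which sets C8' and C7' together, and the C7' hydroxyl of 7 then lactonises onto the methyl ester, a closure that translates the syn aldol into the trans-4,5-disubstituted lactone.

Step 4
Reactants: 8 trans lactone imide
Product: 10 (2S,3S)-2-Ar-5-oxooxolane-3-carboxylic acid (trans aryl paraconic acid), via peroxy acid 9 (not isolated)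
Conditions: LiOH, H2O2, THF/H2O, 0 °C; aq. Na2SO3; 1 M HCl to pH 3
Reagents that add atoms: hydrogen peroxide, OO
Why: Hydroperoxide cleavage of an N-acyl oxazolidinone attacks the exocyclic imide carbonyl in preference to the lactone and the carbamate, sulfite reduces peroxy acid 9, and acidification re-closes any lactone that opened, while the medium is too weakly basic to epimerise C8'.

Step 5
Reactants: 10 trans aryl paraconic acid
Product: 11 (4R,5S)-5-Ar-4-(hydroxymethyl)oxolan-2-one
Conditions: BH3·THF, THF, 0 °C → rt; H2O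
Reagents that add atoms: none
Why: Borane reduces a free carboxylic acid much faster than a lactone (chemoselective acid reduction), and its non-basic medium avoids the translactonisation by which the new C9' hydroxyl could swap places with the C7' oxygen.

Step 6
Reactants: 11 hydroxymethyl lactone
Product: 12 (4R,5S)-5-Ar-4-[(2-methoxypropan-2-yl)oxymethyl]oxolan-2-one (MOP ether)
Conditions: 2-methoxypropene, PPTS (2 mol%), CH2Cl2, 0 °C; Et3N quench
Reagents that add atoms: 2-methoxypropene, C=C(C)OC
Why: Acid-catalysed addition of the alcohol to an enol ether (mixed ketal formation) gives an achiral, base-stable, non-migrating protecting group that is deliberately more acid-labile than the aryl epoxide made in step 8.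

Step 7
Reactants: 12 MOP ether lactone
Product: 15 (4R,5S)-3-bromo-5-Ar-4-(MOP-oxymethyl)oxolan-2-one (epimers at C8), via lithium enolate 13 (not isolated), via silyl ketene acetal 14 (not isolated)
Conditions: LiN(SiMe3)2, THF, −78 °C; Me3SiCl; NBS, −78 → −40 °C; aq. NaHCO3
Reagents that add atoms: N-bromosuccinimide, O=C1CCC(=O)N1Br; chlorotrimethylsilane, C[Si](C)(C)Cl (its atoms stay only in 14)
Why: Electrophilic bromination of a silyl ketene acetal: trapping enolate 13 as 14 before NBS arrives prevents proton exchange and dibromination and outpaces ring bromination of the arene, and the configuration at C8 is of no concern because step 8 planarises it.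

Step 8
Reactants: 15 α-bromo lactone; 2 O-TIPS vanillin
Product: 18 spiro epoxy lactone (7S,8R,7'S,8'R), via potassium bromo enolate 16 (not isolated), via bromo aldolate 17 (not isolated)
Conditions: KOt-Bu (1 M in THF, slow addition to 15 + 2), THF, −78 → −20 °C; pH 7 buffer
Reagents that add atoms: none
Why: Darzens glycidic ester condensation, known for α-halo esters and α-halo lactones with aromatic aldehydes: tert-butoxide removes the acidic C8–H of 15 faster than it can induce loss of HBr, enolate 16 adds to the carbonyl carbon of 2 (C7–C8), and alkoxide 17 displaces bromide (C8–O). The only ring closed is the oxirane, by a 3-exo-tet displacement that needs O–C7–C8–Br antiperiplanar and inverts C8. C8 is controlled by the neighbouring C8' stereocentre: the aldehyde approaches the enolate face opposite the CH2OMOP arm, bromine is pushed onto the face of that arm, and inversion then leaves oxygen anti and C7 syn to C9', the arrangement of the cis-fused target. C7 is controlled by the reversibility of the aldol step: the aldolates equilibrate through 16 and 2, and the one that reaches the closing conformation with its aryl group turned away from the lactone carbonyl should close faster, giving the trans glycidate geometry (aryl cis to C8'). The step needs facial selectivity, aryl/carbonyl selectivity and enolisation in preference to elimination; the first is secured by the arm on the carbon next to the reacting centre, the second by the potassium counter-ion and the tert-butanol that keep the aldol reversible, the third by adding base slowly to a cold mixture of both partners so that 16 is trapped as it forms. No silyl group sits on an aliphatic oxygen, so alkoxide 17 cannot be diverted by silyl migration.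

Step 9
Reactants: 18 spiro epoxy lactone
Product: 20 8-hydroxy furofuranone (7R,8R,7'S,8'R) containing rings A (lactone) plus B, via hydroxy epoxide 19 (not isolated)
Conditions: camphor-10-sulfonic acid (10 mol%), water-saturated CH2Cl2, −20 → 0 °C; Et3N quench
Reagents that add atoms: none
Why: Acid first hydrolyses the very labile mixed ketal, so the epoxide is never activated without its internal nucleophile, and the C9' hydroxyl of 19 then opens the protonated oxirane at benzylic C7 in an aryl-assisted 5-endo hydroxy-epoxide cyclisation (the 4-exo alternative at C8 is strained and electronically disfavoured next to the carbonyl), with inversion at C7 that puts the aryl group on the convex face cis to the freed C8 hydroxyl, while intact ring A holds C7 and C9' cis and keeps the C7' oxygen out of the competition.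

Step 10
Reactants: 20 8-hydroxy furofuranone
Product: 21 triol (7R,8S,7'S,8'R): ring B oxolane bearing Ar at C7, OH and CH2OH at C8, CH(OH)Ar at C8'
Conditions: LiBH4, THF, 0 °C → rt; H2O
Reagents that add atoms: none
Why: Borohydride reduction of a lactone to the diol, accelerated here by the α-hydroxyl group, touches no stereocentre and spares aryl silyl ethers and benzylic ethers.

Step 11
Reactants: 21 triol
Product: 23 O,O'-bis(TIPS) 1-hydroxypinoresinol (7R,8S,7'S,8'R), via primary mesylate 22 (not isolated)
Conditions: MsCl (1.05 equiv), Et3N, CH2Cl2, −20 °C → rt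
Reagents that add atoms: methanesulfonyl chloride, CS(=O)(=O)Cl (its atoms stay only in 22)
Why: Selective sulfonylation of the only primary hydroxyl followed by an intramolecular Williamson-type 5-exo-tet etherification by the C7' hydroxyl, a standard way from furofuranone-derived diols to furofurans, forms the O–C9 bond without touching the C7'–O bond, so C7' is retained, and the cis arrangement of C9 and C7' on ring B together with the geminal substitution at C8 favours the oxolane over an oxirane from the neutral tertiary hydroxyl.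

Step 12
Reactants: 23 O,O'-bis(TIPS) 1-hydroxypinoresinol
Product: 24 O,O'-bis(TIPS) 1-acetoxypinoresinol
Conditions: Ac2O, Et3N, DMAP, CH2Cl2, rt → 40 °C
Reagents that add atoms: acetic anhydride, CC(=O)OC(C)=O
Why: DMAP-catalysed acylation is the usual answer to a hindered tertiary alcohol, and since the C8 hydroxyl is the only free one the reaction can be pushed with excess anhydride and mild heat under basic conditions that cannot epimerise the benzylic ethers.

Step 13
Reactants: 24 O,O'-bis(TIPS) 1-acetoxypinoresinol
Product: 25 1-acetoxypinoresinol (7R,8S,7'S,8'R)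
Conditions: Bu4NF, AcOH (one equivalent of each per silyl group), THF, 0 °C
Reagents that add atoms: none
Why: Fluoride-induced desilylation cleaves aryl silyl ethers within minutes because phenoxide leaves silicon easily, and buffering with acetic acid keeps the medium too weakly basic for loss or migration of the acetate or for quinone methide formation at C7 and C7'.

Compound list
1 | vanillin | COc1cc(C=O)ccc1O | starting material
2 | 3-methoxy-4-(triisopropylsilyloxy)benzaldehyde | COc1cc(C=O)ccc1O[Si](C(C)C)(C(C)C)C(C)C | intermediate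
3 | (S)-4-benzyl-1,3-oxazolidin-2-one | O=C1N[C@@H](Cc2ccccc2)CO1 | starting material
4 | methyl 4-chloro-4-oxobutanoate | COC(=O)CCC(=O)Cl | starting material
5 | methyl 4-[(4S)-4-benzyl-2-oxo-1,3-oxazolidin-3-yl]-4-oxobutanoate | COC(=O)CCC(=O)N1[C@@H](Cc2ccccc2)COC1=O | intermediate
6 | Z dibutylboron enolate of 5 (OB cis to CH2CO2Me) | COC(=O)C/C=C(\OB(CCCC)CCCC)N1[C@@H](Cc2ccccc2)COC1=O | intermediate
7 | syn aldol adduct, methyl (3S,4S)-3-[(4S)-4-benzyl-2-oxo-1,3-oxazolidine-3-carbonyl]-4-hydroxy-4-Ar-butanoate | COc1cc([C@@H](O)[C@H](CC(=O)OC)C(=O)N2[C@@H](Cc3ccccc3)COC2=O)ccc1O[Si](C(C)C)(C(C)C)C(C)C | intermediate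
8 | (4S)-4-benzyl-3-[(2S,3S)-2-Ar-5-oxooxolane-3-carbonyl]-1,3-oxazolidin-2-one (trans lactone) | COc1cc([C@H]2OC(=O)C[C@@H]2C(=O)N3[C@@H](Cc4ccccc4)COC3=O)ccc1O[Si](C(C)C)(C(C)C)C(C)C | intermediate
9 | (2S,3S)-2-Ar-5-oxooxolane-3-carboperoxoic acid | COc1cc([C@H]2OC(=O)C[C@@H]2C(=O)OO)ccc1O[Si](C(C)C)(C(C)C)C(C)C | intermediate
10 | (2S,3S)-2-Ar-5-oxooxolane-3-carboxylic acid (trans) | COc1cc([C@H]2OC(=O)C[C@@H]2C(=O)O)ccc1O[Si](C(C)C)(C(C)C)C(C)C | intermediate
11 | (4R,5S)-5-Ar-4-(hydroxymethyl)oxolan-2-one (trans) | COc1cc([C@H]2OC(=O)C[C@@H]2CO)ccc1O[Si](C(C)C)(C(C)C)C(C)C | intermediate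
12 | (4R,5S)-5-Ar-4-[(2-methoxypropan-2-yl)oxymethyl]oxolan-2-one | COc1cc([C@H]2OC(=O)C[C@@H]2COC(C)(C)OC)ccc1O[Si](C(C)C)(C(C)C)C(C)C | intermediate
13 | lithium enolate of 12 | COc1cc([C@H]2OC([O-])=C[C@@H]2COC(C)(C)OC)ccc1O[Si](C(C)C)(C(C)C)C(C)C.[Li+] | intermediate
14 | trimethylsilyl ketene acetal of 12 | COc1cc([C@H]2OC(O[Si](C)(C)C)=C[C@@H]2COC(C)(C)OC)ccc1O[Si](C(C)C)(C(C)C)C(C)C | intermediate
15 | (4R,5S)-3-bromo-5-Ar-4-[(2-methoxypropan-2-yl)oxymethyl]oxolan-2-one, aryl trans to the side arm, both epimers at the bromide carbon C8 | COc1cc([C@H]2OC(=O)C(Br)[C@@H]2COC(C)(C)OC)ccc1O[Si](C(C)C)(C(C)C)C(C)C | intermediate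
16 | potassium enolate of 15 | COc1cc([C@H]2OC([O-])=C(Br)[C@@H]2COC(C)(C)OC)ccc1O[Si](C(C)C)(C(C)C)C(C)C.[K+] | intermediate
17 | potassium bromo aldolate: on ring A, C7 anti and Br syn to the C9' arm | COc1cc([C@H]2OC(=O)[C@@](Br)([C@@H]([O-])c3ccc(O[Si](C(C)C)(C(C)C)C(C)C)c(OC)c3)[C@@H]2COC(C)(C)OC)ccc1O[Si](C(C)C)(C(C)C)C(C)C.[K+] | intermediate
18 | (7S,8R,7'S,8'R) spiro epoxy lactone: ring A lactone (C9=O) spiro at C8 to the C7–C8 oxirane, epoxide O anti and C7 syn to the CH2OMOP arm, C7 aryl trans to C9=O | COc1cc([C@H]2OC(=O)[C@@]3(O[C@H]3c4ccc(O[Si](C(C)C)(C(C)C)C(C)C)c(OC)c4)[C@@H]2COC(C)(C)OC)ccc1O[Si](C(C)C)(C(C)C)C(C)C | intermediate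
19 | hydroxy epoxide, 18 with free C9' hydroxyl | COc1cc([C@H]2OC(=O)[C@@]3(O[C@H]3c4ccc(O[Si](C(C)C)(C(C)C)C(C)C)c(OC)c4)[C@@H]2CO)ccc1O[Si](C(C)C)(C(C)C)C(C)C | intermediate
20 | (7R,8R,7'S,8'R) cis-fused 8-hydroxy furofuranone, C9=O, both aryl groups exo, C8–OH cis to C8'–H | COc1cc([C@H]2OC(=O)[C@]3(O)[C@@H](c4ccc(O[Si](C(C)C)(C(C)C)C(C)C)c(OC)c4)OC[C@H]23)ccc1O[Si](C(C)C)(C(C)C)C(C)C | intermediate
21 | (7R,8S,7'S,8'R) triol: ring B oxolane with C7 aryl, C8 OH and CH2OH, C8' CH(OH)Ar | COc1cc([C@@H](O)[C@H]2CO[C@H](c3ccc(O[Si](C(C)C)(C(C)C)C(C)C)c(OC)c3)[C@@]2(O)CO)ccc1O[Si](C(C)C)(C(C)C)C(C)C | intermediate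
22 | C9 methanesulfonate of 21 | COc1cc([C@@H](O)[C@H]2CO[C@H](c3ccc(O[Si](C(C)C)(C(C)C)C(C)C)c(OC)c3)[C@@]2(O)COS(C)(=O)=O)ccc1O[Si](C(C)C)(C(C)C)C(C)C | intermediate
23 | O,O'-bis(triisopropylsilyl) 1-hydroxypinoresinol (7R,8S,7'S,8'R) | COc1cc([C@H]2OC[C@]3(O)[C@@H](c4ccc(O[Si](C(C)C)(C(C)C)C(C)C)c(OC)c4)OC[C@H]23)ccc1O[Si](C(C)C)(C(C)C)C(C)C | intermediate
24 | O,O'-bis(triisopropylsilyl) 1-acetoxypinoresinol (7R,8S,7'S,8'R) | COc1cc([C@H]2OC[C@]3(OC(C)=O)[C@@H](c4ccc(O[Si](C(C)C)(C(C)C)C(C)C)c(OC)c4)OC[C@H]23)ccc1O[Si](C(C)C)(C(C)C)C(C)C | intermediate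
25 | 1-acetoxypinoresinol (7R,8S,7'S,8'R) | COc1cc([C@H]2OC[C@]3(OC(C)=O)[C@@H](c4ccc(O)c(OC)c4)OC[C@H]23)ccc1O | target

Total step count: 13
Longest linear sequence: 12 steps (steps 2 to 13 from 3 and 4; equally steps 1 and 3 to 13 from 1)

Steps most likely to fail

Step 8 (Darzens union).
- What may go wrong: base-induced loss of HBr from 15, decay of enolate 16 before it is trapped, or weak facial or aryl/carbonyl selectivity.
- Fallback (sets out from 12 and 2, comes back at 18): the C7–C8 bond is made by an ordinary aldol reaction and the C8 oxygen is brought in afterwards by epoxidation. Enolate 13 (LiN(SiMe3)2, THF, −78 °C) is added to 2 to give the aldol adduct F1. Acetylation (Ac2O, Et3N, DMAP, CH2Cl2) gives the benzylic acetate F2. DBU then removes acetic acid by E1cB elimination to give the (E)-arylidene lactone F3, whose aryl group already lies trans to the carbonyl. Stereospecific epoxidation with dimethyldioxirane (acetone, 0 °C), a reagent type known to epoxidise electron-rich cinnamates, should attack the face opposite the CH2OMOP arm and deliver 18.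

Step 9 (ketal cleavage and ring B closure).
- What may go wrong: ionisation at C7 followed by acyl migration instead of capture, capture through a fully free cation with erosion of configuration at C7, or translactonisation of 19 before the epoxide opens.
- Fallback (sets out from 18, comes back at 20): nucleophile and electrophile change roles, so that ring B is closed at primary C9' and not at C7. A water-rich medium (HClO4 cat., THF/H2O, 0 °C) removes the ketal. Water in large excess then opens the epoxide at C7 with inversion to give the trihydroxy lactone F4, a stage at which epimers at C7 can be separated. Selective mesylation of the primary hydroxyl (MsCl, 2,4,6-collidine, CH2Cl2, 0 °C) gives the C9' mesylate F5. Warming with Et3N lets the C7 hydroxyl displace it in a 5-exo-tet closure that leaves C7 untouched and gives 20.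

Step 11 (ring A closure).
- What may go wrong: competing activation of the benzylic C7' hydroxyl with ionisation and erosion of C7', slow displacement at the neopentyl-type C9, or participation of the C8 hydroxyl.
- Fallback (sets out from 20, comes back at 23): ring A is never opened. i-Bu2AlH (CH2Cl2, −78 °C) stops at the lactol F6. Ionic reduction through its oxocarbenium ion (Et3SiH, BF3·OEt2, CH2Cl2, −78 → −40 °C) gives 23 directly. The low temperature is needed to keep the benzylic C–O bonds from ionising.

Further compounds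
F1 | step 8 | aldol adduct of 12 and 2 (C7 anti to the C9' arm at C8, both C7 carbinol epimers) | COc1cc([C@H]2OC(=O)[C@@H](C(O)c3ccc(O[Si](C(C)C)(C(C)C)C(C)C)c(OC)c3)[C@@H]2COC(C)(C)OC)ccc1O[Si](C(C)C)(C(C)C)C(C)C
F2 | step 8 | benzylic acetate of F1 | COc1cc([C@H]2OC(=O)[C@@H](C(OC(C)=O)c3ccc(O[Si](C(C)C)(C(C)C)C(C)C)c(OC)c3)[C@@H]2COC(C)(C)OC)ccc1O[Si](C(C)C)(C(C)C)C(C)C
F3 | step 8 | (E)-arylidene lactone, C7=C8, aryl trans to C9=O | COc1cc([C@H]2OC(=O)/C(=C/c3ccc(O[Si](C(C)C)(C(C)C)C(C)C)c(OC)c3)[C@@H]2COC(C)(C)OC)ccc1O[Si](C(C)C)(C(C)C)C(C)C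
F4 | step 9 | (7R,8R,7'S,8'R) trihydroxy lactone with OH at C7, C8 and C9' | COc1cc([C@H]2OC(=O)[C@](O)([C@H](O)c3ccc(O[Si](C(C)C)(C(C)C)C(C)C)c(OC)c3)[C@@H]2CO)ccc1O[Si](C(C)C)(C(C)C)C(C)C
F5 | step 9 | C9' methanesulfonate of F4 | COc1cc([C@H]2OC(=O)[C@](O)([C@H](O)c3ccc(O[Si](C(C)C)(C(C)C)C(C)C)c(OC)c3)[C@@H]2COS(C)(=O)=O)ccc1O[Si](C(C)C)(C(C)C)C(C)C
F6 | step 11 | C9 lactol of 20 (both anomers) | COc1cc([C@H]2OC(O)[C@]3(O)[C@@H](c4ccc(O[Si](C(C)C)(C(C)C)C(C)C)c(OC)c4)OC[C@H]23)ccc1O[Si](C(C)C)(C(C)C)C(C)C
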